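The cyclopentane ring (C1–C5) bears a CH2O arm at C1, methyl at C2, oxygen at C3 and a CH(CH2OH)2 arm at C5. The C1 arm carbon and one CH2O carbon of the C5 arm can be bridged by a single oxygen into a temporary pyran acetal ring. The carbocycle therefore unravels to a but-2-ynal acetal, a vinyl group and CO. One Pauson–Khand reaction of mixed acetal 10, an acetal-tethered 1,7-enyne whose controlling stereocentre is the allylic arm carbon, forms C1–C5, C3–C4 and C2–C3, closes both rings and sets C5. C1 and C2 are then equilibrated. C3 is reduced and inverted on esterification with two periodate-releasable acids 29.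

Key step: step 5

Remark on numbering: C1–C5 as defined above are used for all monocyclic compounds. In the cyclopenta[c]pyran names of 12–14, C7a = C1, C7 = C2, C6 = C3, C5 = C4 and C4a = C5.
Remark on mixtures: the acetal or lactol carbon of 10–14 and the C3 carbinol of 15 and 17 are carried as epimer mixtures, because both centres are erased in steps 7 and 9. Their SMILES leave these centres open.
Assumption: enone 21 is bought as the enantiopure building block derived from D-ribose.

Step 1
Reactants: 1 (S)-4-benzyl-1,3-oxazolidin-2-one; 2 (E)-but-2-enoyl chloride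
Product: 4 (S)-4-benzyl-3-[(E)-but-2-enoyl]-1,3-oxazolidin-2-one, via N-lithio oxazolidinone 3 (not isolated)
Conditions: n-BuLi, THF, −78 °C; then 2, −78 → 0 °C
Reagents that add atoms: (E)-but-2-enoyl chloride (2), C/C=C/C(=O)Cl
Why: N-acylation of the lithiated Evans oxazolidinone with an acid chloride is the standard imide synthesis and creates no stereocentre.

Step 2
Reactants: 4 (S)-4-benzyl-3-[(E)-but-2-enoyl]-1,3-oxazolidin-2-one; 5 benzyl chloromethyl ether
Product: 7 (S)-4-benzyl-3-[(2R)-2-(benzyloxymethyl)but-3-enoyl]-1,3-oxazolidin-2-one, via sodium dienolate 6 (not isolated)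
Conditions: NaN(SiMe3)2, THF, −78 °C; then 5, −78 → −40 °C; AcOH quench
Reagents that add atoms: benzyl chloromethyl ether (5), ClCOCc1ccccc1
Why: Deconjugative Evans asymmetric alkylation: γ-deprotonation gives the chelated Z-dienolate, which reacts at its α-carbon with the reactive chloromethyl ether on the face opposite the auxiliary benzyl group and so sets the 2R centre, and a benzyl ether is chosen because, unlike a silyl group, it cannot wander between the two oxygen atoms of monoprotected diol 8 and thereby racemise it.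

Step 3
Reactants: 7 (S)-4-benzyl-3-[(2R)-2-(benzyloxymethyl)but-3-enoyl]-1,3-oxazolidin-2-one
Product: 8 (2S)-2-(benzyloxymethyl)but-3-en-1-ol
Conditions: LiBH4, MeOH (1 equiv), Et2O, 0 °C
Reagents that add atoms: none
Why: Reductive cleavage of the N-acyl oxazolidinone with LiBH4 converts the imide carbonyl into CH2OH, leaves the vinyl group and the α-centre untouched and returns the auxiliary.

Step 4
Reactants: 8 (2S)-2-(benzyloxymethyl)but-3-en-1-ol; 9 1,1-diethoxybut-2-yne
Product: 10 1-ethoxybut-2-yn-1-yl (2R)-2-(benzyloxymethyl)but-3-en-1-yl ether (mixed acetal of but-2-ynal; both acetal epimers)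
Conditions: 9 (4 equiv), PPTS (cat.), toluene, 5 Å MS, 80 °C
Reagents that add atoms: 1,1-diethoxybut-2-yne (9), CC#CC(OCC)OCC
Why: Acid-catalysed transacetalisation, in which the excess of 9 and the trapping of ethanol favour exchange of a single ethoxy group; the new acetal carbon forms as both epimers, which is harmless because it ends as the C1 CH2O carbon.

Step 5
Reactants: 10 1-ethoxybut-2-yn-1-yl (2R)-2-(benzyloxymethyl)but-3-en-1-yl ether
Product: 12 (4R,4aS)-4-(benzyloxymethyl)-1-ethoxy-7-methyl-3,4,4a,5-tetrahydro-1H-cyclopenta[c]pyran-6-one, via hexacarbonyldicobalt alkyne complex 11 (not isolated)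
Conditions: Co2(CO)8 (1.1 equiv), CH2Cl2, rt; then N-methylmorpholine N-oxide (8 equiv), 0 °C → rt
Reagents that add atoms: Co2(CO)8 as the source of CO, [Co].[Co].[C-]#[O+].[C-]#[O+].[C-]#[O+].[C-]#[O+].[C-]#[O+].[C-]#[O+].[C-]#[O+].[C-]#[O+]
Why: Co2(CO)8 (zerovalent cobalt) loses two CO and binds the alkyne as complex 11; oxidation of a CO ligand by the N-oxide frees a site for the vinyl group, which inserts into the Co–C1 bond (C1–C5), CO then inserts into the Co–C4 bond (C3–C4) and reductive elimination forms C2–C3. The closest known reaction type is the intramolecular Pauson–Khand reaction of oxygen-tethered 1,7-enynes to cyclopenta[c]pyran-6-ones, the tether here carrying only one more alkoxy group. The pyran acetal ring closes in the exo mode of alkene insertion (internal alkene carbon onto the tethered alkyne carbon, six-membered), and the cyclopentenone closes by the [2+2+1] sequence of CO insertion and reductive elimination. C5 is controlled by the allylic tether centre, whose CH2OBn group should sit pseudo-equatorial in the chair-like forming pyran and anti to the new C5–C4 bond, giving 4R,4aS, while the C5 epimer is a separable diastereomer. Regiochemistry (methyl-bearing carbon next to C=O, terminal CH2 as C4) is enforced by the tether. The step needs the propargylic acetal to survive, which the neutral, Lewis-acid-free N-oxide conditions secure by avoiding a cobalt-stabilised propargyl cation.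

Step 6
Reactants: 12 (4R,4aS)-4-(benzyloxymethyl)-1-ethoxy-7-methyl-3,4,4a,5-tetrahydro-1H-cyclopenta[c]pyran-6-one
Product: 13 (4R,4aS,7R,7aR)-1-ethoxy-4-(hydroxymethyl)-7-methyl-3,4,4a,5,7,7a-hexahydro-1H-cyclopenta[c]pyran-6-one (cis-fused; methyl on the concave face)
Conditions: H2 (4 atm), 10% Pd/C, EtOAc–EtOH, rt
Reagents that add atoms: none
Why: Heterogeneous catalytic hydrogenation adds H2 syn to the tetrasubstituted enone alkene, as with 2,3-dialkylcyclopent-2-enones, from the convex face that carries H-5, so that H-1, H-2 and H-5 end up cis, and the same catalyst hydrogenolyses the benzyl ether.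

Step 7
Reactants: 13 (4R,4aS,7R,7aR)-1-ethoxy-4-(hydroxymethyl)-7-methyl-3,4,4a,5,7,7a-hexahydro-1H-cyclopenta[c]pyran-6-one
Product: 15 all-cis tetraol 2-[4-hydroxy-2-(hydroxymethyl)-3-methylcyclopentyl]propane-1,3-diol (1R,2R,5R in the ring numbering used here; C3 both epimers), via cis-fused keto lactol 14 (not isolated)
Conditions: TsOH·H2O (0.1 equiv), THF–H2O (1:1), 40 °C; then NaBH4 (excess), 0 °C
Reagents that add atoms: water, O
Why: Acetal hydrolysis followed by borohydride reduction of the lactol (through its open aldehyde) and of the ketone opens the pyran ring for good, which is needed because C1 could otherwise only equilibrate between cis- and trans-fused lactols expected to be close in energy; the water-rich medium disfavours closure of the free CH2OH onto the lactol carbon, and the C3 configuration is irrelevant here.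

Step 8
Reactants: 15 all-cis tetraol; 16 2,2-dimethoxypropane
Product: 17 all-cis acetonide diol [(1R,2R,5R)-5-(2,2-dimethyl-1,3-dioxan-5-yl)-3-hydroxy-2-methylcyclopentyl]methanol (C3 both epimers)
Conditions: 16, PPTS (cat.), acetone, rt
Reagents that add atoms: 2,2-dimethoxypropane (16), COC(C)(C)OC
Why: Thermodynamic acetonide formation picks the only 1,3-diol, since the six-membered 1,3-dioxane is favoured over the seven- and eight-membered alternatives, and leaves free exactly the two hydroxy groups that are to be acylated.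

Step 9
Reactants: 17 all-cis acetonide diol
Product: 19 (1S,2R,5S)-5-(2,2-dimethyl-1,3-dioxan-5-yl)-2-methyl-3-oxocyclopentane-1-carbaldehyde (all neighbours trans), via all-cis keto aldehyde 18 (not isolated)
Conditions: (COCl)2, DMSO, CH2Cl2, −78 °C; Et3N, −78 °C → rt; then DBU (0.2 equiv), rt
Reagents that add atoms: none
Why: Swern oxidation gives a keto aldehyde in which C1 (α to CHO) and C2 (α to C3=O) are both enolisable, and base-catalysed epimerisation around the fixed C5 centre should settle on the isomer with CHO anti to both the methyl and the dioxanyl group, no lactol being possible now.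

Step 10
Reactants: 19 (1S,2R,5S)-5-(2,2-dimethyl-1,3-dioxan-5-yl)-2-methyl-3-oxocyclopentane-1-carbaldehyde
Product: 20 [(1S,2R,3S,5R)-5-(2,2-dimethyl-1,3-dioxan-5-yl)-3-hydroxy-2-methylcyclopentyl]methanol (3-OH cis to the 2-methyl group)
Conditions: LiBH(s-Bu)3 (2.5 equiv), THF, −78 °C; then NaOH, H2O2, 0 °C
Reagents that add atoms: none
Why: Sterically controlled hydride reduction, as with 2,3-disubstituted cyclopentanones of the prostaglandin E type: the bulky borohydride attacks C3 anti to the adjacent methyl and to the C5 group, which sets 3S, and it reduces the aldehyde as well; a small borohydride would face the same bias less cleanly, so C3 is deliberately made in the epimeric form and inverted in step 15.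

Step 11
Reactants: 21 (3aR,6aR)-2,2-dimethyl-3a,6a-dihydro-4H-cyclopenta[d][1,3]dioxol-4-one
Product: 22 (3aR,6aR)-2,2-dimethyltetrahydro-4H-cyclopenta[d][1,3]dioxol-4-one
Conditions: H2 (1 atm), 10% Pd/C, EtOAc, rt
Reagents that add atoms: none
Why: Catalytic hydrogenation saturates the enone alkene and leaves the two dioxolane stereocentres untouched.

Step 12
Reactants: 22 (3aR,6aR)-2,2-dimethyltetrahydro-4H-cyclopenta[d][1,3]dioxol-4-one; 23 methyl bromoacetate
Product: 25 methyl 2-[(3aR,5S,6aR)-2,2-dimethyl-4-oxotetrahydro-4H-cyclopenta[d][1,3]dioxol-5-yl]acetate, via lithium enolate 24 (not isolated)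
Conditions: LiN(i-Pr)2, THF, −78 °C; then 23, DMPU, −78 → −30 °C
Reagents that add atoms: methyl bromoacetate (23), COC(=O)CBr
Why: Kinetic enolate alkylation: the amide base removes a C5 proton on the side away from the oxygenated α-carbon, and the bromoacetate enters on the convex face anti to the dioxolane, which sets 5S, the later side-chain stereocentre.

Step 13
Reactants: 25 methyl 2-[(3aR,5S,6aR)-2,2-dimethyl-4-oxotetrahydro-4H-cyclopenta[d][1,3]dioxol-5-yl]acetate; 26 ethyltriphenylphosphonium bromide
Product: 28 methyl 2-[(3aS,4E,5S,6aR)-4-ethylidene-2,2-dimethyltetrahydro-4H-cyclopenta[d][1,3]dioxol-5-yl]acetate (methyl cis to C5), via ethylidenetriphenylphosphorane 27 (not isolated)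
Conditions: 26, KOt-Bu, THF, 0 °C; then 25, 0 °C → rt
Reagents that add atoms: ethyltriphenylphosphonium bromide (26), CC[P+](c1ccccc1)(c1ccccc1)c1ccccc1.[Br-]
Why: Wittig olefination with a lithium-free non-stabilised ylide under kinetic control, which should place the ylide methyl cis to the bulkier α-carbon (C5, carbon-branched) rather than the oxygen-bearing C3a, as in the ethylidenation of 17-oxo steroids where the methyl ends up cis to the quaternary carbon; the 4Z isomer is removed by chromatography.

Step 14
Reactants: 28 methyl 2-[(3aS,4E,5S,6aR)-4-ethylidene-2,2-dimethyltetrahydro-4H-cyclopenta[d][1,3]dioxol-5-yl]acetate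
Product: 29 2-[(3aS,4E,5S,6aR)-4-ethylidene-2,2-dimethyltetrahydro-4H-cyclopenta[d][1,3]dioxol-5-yl]acetic acid
Conditions: LiOH, THF–H2O, 0 °C → rt; then 1 M HCl to pH 4, 0 °C
Reagents that add atoms: lithium hydroxide, [Li+].[OH-]
Why: Ester saponification, to which the acetonide and the alkene are inert, and C5 is no longer α to a carbonyl group and cannot epimerise.

Step 15
Reactants: 20 [(1S,2R,3S,5R)-5-(2,2-dimethyl-1,3-dioxan-5-yl)-3-hydroxy-2-methylcyclopentyl]methanol; 29 2-[(3aS,4E,5S,6aR)-4-ethylidene-2,2-dimethyltetrahydro-4H-cyclopenta[d][1,3]dioxol-5-yl]acetic acid (two molecules)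
Product: 31 bis-ester of the (1S,2R,3R,5R) core acetonide carrying the acyl group of 29 on the C1 CH2O group and on O-3, via primary monoester 30 (not isolated)
Conditions: 29 (2.6 equiv), PPh3, DIAD, THF, 0 °C → rt
Reagents that add atoms: none
Why: Twofold Mitsunobu esterification: the primary alcohol is esterified first, and the C3 oxyphosphonium ion is then displaced by the carboxylate in an SN2 reaction from the open face anti to the C2 methyl group, which inverts C3 to the required 3R configuration, as known for the inversion of 9α-hydroxy prostaglandins.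

Step 16
Reactants: 31 bis-ester tris-acetonide
Product: 32 hexaol: the same bis-ester with a free CH(CH2OH)2 arm and a free cis-1,2-diol in each side-chain ring
Conditions: AcOH–H2O (4:1), 45 °C
Reagents that add atoms: none
Why: Acid-catalysed hydrolysis of the three isopropylidene acetals spares esters and alkenes, and lactonisation or acyl shift is geometrically disfavoured because each CH2CO2R group is trans to the diol of its ring.

Step 17
Reactants: 32 hexaol
Product: 33 [(1S,2R,3R,5R)-5-(1,3-dihydroxypropan-2-yl)-3-{[(3S,4E)-4-formyl-3-(2-oxoethyl)hex-4-enoyl]oxy}-2-methylcyclopentyl]methyl (3S,4E)-4-formyl-3-(2-oxoethyl)hex-4-enoate (CNP0313563.1)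
Conditions: NaIO4 (2.4 equiv), THF–H2O, 0 °C → rt
Reagents that add atoms: none
Why: Malaprade glycol cleavage: periodate cleaves only the two cis-1,2-diols through cyclic periodate esters, leaves the 1,3-diol alone and turns each side-chain ring into the CH2CHO and 2-ethylidene aldehyde units with the geometry fixed in step 13, which is also the thermodynamically preferred E-enal.

Compound list
1 | (S)-4-benzyl-1,3-oxazolidin-2-one | O=C1N[C@@H](Cc2ccccc2)CO1 | starting material
2 | (E)-but-2-enoyl chloride | C/C=C/C(=O)Cl | starting material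
3 | N-lithio-(S)-4-benzyl-1,3-oxazolidin-2-one | [Li+].O=C1[N-][C@@H](Cc2ccccc2)CO1 | intermediate
4 | (S)-4-benzyl-3-[(E)-but-2-enoyl]-1,3-oxazolidin-2-one | C/C=C/C(=O)N1C(=O)OC[C@@H]1Cc1ccccc1 | intermediate
5 | benzyl chloromethyl ether | ClCOCc1ccccc1 | starting material
6 | sodium Z-dienolate of 4 | [Na+].C=C/C=C(\[O-])N1C(=O)OC[C@@H]1Cc1ccccc1 | intermediate
7 | (S)-4-benzyl-3-[(2R)-2-(benzyloxymethyl)but-3-enoyl]-1,3-oxazolidin-2-one | O=C([C@@H](COCc1ccccc1)C=C)N1C(=O)OC[C@@H]1Cc1ccccc1 | intermediate
8 | (2S)-2-(benzyloxymethyl)but-3-en-1-ol | OC[C@@H](COCc1ccccc1)C=C | intermediate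
9 | 1,1-diethoxybut-2-yne | CC#CC(OCC)OCC | starting material
10 | 1-ethoxybut-2-yn-1-yl (2R)-2-(benzyloxymethyl)but-3-en-1-yl ether, both acetal epimers | CC#CC(OCC)OC[C@@H](COCc1ccccc1)C=C | intermediate
11 | Co2(CO)6 complex of the alkyne of 10 | CC12C3(C(OCC)OC[C@@H](COCc4ccccc4)C=C)[Co-3]1(C#[O+])(C#[O+])(C#[O+])[Co-3]23(C#[O+])(C#[O+])C#[O+] | intermediate
12 | (4R,4aS)-4-(benzyloxymethyl)-1-ethoxy-7-methyl-3,4,4a,5-tetrahydro-1H-cyclopenta[c]pyran-6-one | CC1=C2C(OCC)OC[C@@H](COCc3ccccc3)[C@@H]2CC1=O | intermediate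
13 | (4R,4aS,7R,7aR)-1-ethoxy-4-(hydroxymethyl)-7-methyl-3,4,4a,5,7,7a-hexahydro-1H-cyclopenta[c]pyran-6-one | C[C@@H]1[C@@H]2C(OCC)OC[C@@H](CO)[C@@H]2CC1=O | intermediate
14 | (4R,4aS,7R,7aR)-1-hydroxy-4-(hydroxymethyl)-7-methyl-3,4,4a,5,7,7a-hexahydro-1H-cyclopenta[c]pyran-6-one | C[C@@H]1[C@@H]2C(O)OC[C@@H](CO)[C@@H]2CC1=O | intermediate
15 | all-cis tetraol, 2-[4-hydroxy-2-(hydroxymethyl)-3-methylcyclopentyl]propane-1,3-diol, 1R,2R,5R in the ring numbering used here, C3 open | C[C@@H]1[C@H](CO)[C@H](C(CO)CO)CC1O | intermediate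
16 | 2,2-dimethoxypropane | COC(C)(C)OC | starting material
17 | [(1R,2R,5R)-5-(2,2-dimethyl-1,3-dioxan-5-yl)-3-hydroxy-2-methylcyclopentyl]methanol, C3 open | C[C@@H]1[C@H](CO)[C@H](C2COC(C)(C)OC2)CC1O | intermediate
18 | (1R,2R,5S)-5-(2,2-dimethyl-1,3-dioxan-5-yl)-2-methyl-3-oxocyclopentane-1-carbaldehyde (all cis) | C[C@@H]1[C@H](C=O)[C@H](C2COC(C)(C)OC2)CC1=O | intermediate
19 | (1S,2R,5S)-5-(2,2-dimethyl-1,3-dioxan-5-yl)-2-methyl-3-oxocyclopentane-1-carbaldehyde (all trans) | C[C@@H]1[C@@H](C=O)[C@H](C2COC(C)(C)OC2)CC1=O | intermediate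
20 | [(1S,2R,3S,5R)-5-(2,2-dimethyl-1,3-dioxan-5-yl)-3-hydroxy-2-methylcyclopentyl]methanol | OC[C@@H]1[C@@H](C)[C@@H](O)C[C@H]1C2COC(C)(C)OC2 | intermediate
21 | (3aR,6aR)-2,2-dimethyl-3a,6a-dihydro-4H-cyclopenta[d][1,3]dioxol-4-one | O=C1C=C[C@H]2OC(C)(C)O[C@@H]12 | starting material
22 | (3aR,6aR)-2,2-dimethyltetrahydro-4H-cyclopenta[d][1,3]dioxol-4-one | O=C1CC[C@H]2OC(C)(C)O[C@@H]12 | intermediate
23 | methyl bromoacetate | COC(=O)CBr | starting material
24 | lithium C4–C5 enolate of 22 | [Li+].[O-]C1=CC[C@H]2OC(C)(C)O[C@@H]12 | intermediate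
25 | methyl 2-[(3aR,5S,6aR)-2,2-dimethyl-4-oxotetrahydro-4H-cyclopenta[d][1,3]dioxol-5-yl]acetate | O=C1[C@H](CC(=O)OC)C[C@H]2OC(C)(C)O[C@@H]12 | intermediate
26 | ethyltriphenylphosphonium bromide | CC[P+](c1ccccc1)(c1ccccc1)c1ccccc1.[Br-] | starting material
27 | ethylidenetriphenylphosphorane | CC=P(c1ccccc1)(c1ccccc1)c1ccccc1 | intermediate
28 | methyl 2-[(3aS,4E,5S,6aR)-4-ethylidene-2,2-dimethyltetrahydro-4H-cyclopenta[d][1,3]dioxol-5-yl]acetate | C/C=C1\[C@H](CC(=O)OC)C[C@H]2OC(C)(C)O[C@@H]12 | intermediate
29 | 2-[(3aS,4E,5S,6aR)-4-ethylidene-2,2-dimethyltetrahydro-4H-cyclopenta[d][1,3]dioxol-5-yl]acetic acid | C/C=C1\[C@H](CC(=O)O)C[C@H]2OC(C)(C)O[C@@H]12 | intermediate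
30 | monoester of 20 with 29 at the C1 CH2O group, 3S-OH free | C/C=C1\[C@H](CC(=O)OC[C@@H]3[C@@H](C)[C@@H](O)C[C@H]3C4COC(C)(C)OC4)C[C@H]2OC(C)(C)O[C@@H]12 | intermediate
31 | bis-ester tris-acetonide, core 1S,2R,3R,5R | C/C=C1\[C@H](CC(=O)OC[C@@H]3[C@@H](C)[C@H](OC(=O)C[C@@H]4C[C@H]5OC(C)(C)O[C@H]5/C4=C/C)C[C@H]3C6COC(C)(C)OC6)C[C@H]2OC(C)(C)O[C@@H]12 | intermediate
32 | bis-ester hexaol | C/C=C1\[C@H](CC(=O)OC[C@@H]3[C@@H](C)[C@H](OC(=O)C[C@@H]4C[C@@H](O)[C@@H](O)/C4=C/C)C[C@H]3C(CO)CO)C[C@@H](O)[C@H]1O | intermediate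
33 | CNP0313563.1 | C/C=C(/C=O)[C@@H](CC=O)CC(=O)OC[C@@H]1[C@@H](C)[C@H](OC(=O)C[C@H](CC=O)/C(C=O)=C\C)C[C@H]1C(CO)CO | target

Total step count: 17. Longest linear sequence: 13 steps (steps 1–10 and 15–17). The acid branch (steps 11–14) joins convergently.

Steps most likely to fail

Step 5. The six-ring-forming alkene insertion of a 1,7-enyne is slow. Complex 11 may therefore be lost through decomplexation or through ionisation at the propargylic acetal carbon before it cyclises, and facial selectivity at C5 may be modest. The fallback sets out from 10 and replaces CO by an isocyanide in a nickel-mediated [2+2+1] reaction (Ni(cod)2, zerovalent nickel, PBu3, 2,6-dimethylphenyl isocyanide, THF). This should give the N-(2,6-dimethylphenyl)imine of the bicyclic enone F1. Mild hydrolysis of the imine (aqueous oxalic acid, THF, 0 °C) comes back to the route at 12.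

Step 13. The basic ylide may enolise the ketone, and the kinetic preference for methyl cis to C5 may be weak, so that control of the alkene geometry is poor. The fallback sets out from 25 and gives up kinetic control. The olefination is run as before and the unwanted methyl 2-[(3aS,4Z,5S,6aR)-4-ethylidene-2,2-dimethyltetrahydro-4H-cyclopenta[d][1,3]dioxol-5-yl]acetate F2 is separated on AgNO3-impregnated silica. It is then re-equilibrated by reversible thiyl-radical addition (PhSSPh, hν, benzene) and recycled through the same separation. This comes back to the route at 28.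

Step 15. Activation of the hindered C3 hydroxy group may end in E2 elimination towards C2 or C4, or the weakly acidic aliphatic acid may displace the oxyphosphonium ion too slowly. The fallback sets out from 20 and separates inversion from fragment coupling. A Mitsunobu reaction with the more acidic 4-nitrobenzoic acid (PPh3, DIAD, THF) should give the (1S,2R,3R,5R) bis(4-nitrobenzoate) F3. Methanolysis (K2CO3, MeOH) frees [(1S,2R,3R,5R)-5-(2,2-dimethyl-1,3-dioxan-5-yl)-3-hydroxy-2-methylcyclopentyl]methanol F4. Twofold carbodiimide acylation with 29 (EDC·HCl, DMAP, CH2Cl2), which proceeds with retention, comes back to the route at 31.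

Further compounds
F1 | step 5 | (4R,4aS)-4-(benzyloxymethyl)-N-(2,6-dimethylphenyl)-1-ethoxy-7-methyl-3,4,4a,5-tetrahydro-1H-cyclopenta[c]pyran-6-imine | CC1=C2C(OCC)OC[C@@H](COCc3ccccc3)[C@@H]2CC1=Nc1c(C)cccc1C
F2 | step 13 | methyl 2-[(3aS,4Z,5S,6aR)-4-ethylidene-2,2-dimethyltetrahydro-4H-cyclopenta[d][1,3]dioxol-5-yl]acetate | C/C=C1/[C@H](CC(=O)OC)C[C@H]2OC(C)(C)O[C@@H]12
F3 | step 15 | [(1S,2R,3R,5R)-5-(2,2-dimethyl-1,3-dioxan-5-yl)-2-methyl-3-(4-nitrobenzoyloxy)cyclopentyl]methyl 4-nitrobenzoate | O=C(OC[C@@H]1[C@@H](C)[C@H](OC(=O)c2ccc(cc2)[N+](=O)[O-])C[C@H]1C3COC(C)(C)OC3)c4ccc(cc4)[N+](=O)[O-]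
F4 | step 15 | [(1S,2R,3R,5R)-5-(2,2-dimethyl-1,3-dioxan-5-yl)-3-hydroxy-2-methylcyclopentyl]methanol | OC[C@@H]1[C@@H](C)[C@H](O)C[C@H]1C2COC(C)(C)OC2
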